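The delta run is the neighbour we read first, because its rate per unit of substrate, the rate divided by c(substrate), climbs as the run proceeds.

| flask | substrate | coupling partner | free catalyst | time |
|---|---|---|---|---|
| delta | 0.500 M | 1.25 M | 0.0400 M |  |
| gamma | 0.200 M | 0.950 M | 0.0400 M |  |
| eta | 1.00 M | 1.25 M | 0.0400 M |  |
| beta | 0.250 M | 1.25 M | 0.0130 M | 11 min |

| delta run: time / min | delta run: [product] / M | gamma run: time / min | gamma run: [product] / M | eta run: time / min | eta run: [product] / M |
|---|---|---|---|---|---|
| 0.44 | 0 | 0.44 | 0 | 0.44 | 0.018 |
| 0.70 | 0.023 | 0.70 | 0.013 | 0.70 | 0.026 |
| 1.1 | 0.035 | 1.1 | 0.010 | 1.1 | 0.053 |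
| 1.7 | 0.055 | 1.7 | 0.022 | 1.7 | 0.096 |
| 2.8 | 0.094 | 2.8 | 0.032 | 2.8 | 0.181 |
| 4.4 | 0.156 | 4.4 | 0.055 | 4.4 | 0.313 |
| 6.9 | 0.243 | 6.9 | 0.100 | 6.9 | 0.519 |
| 11 | 0.360 | 11 | 0.125 | 11 | 0.744 |

(readings scatter by 0.005 M)

- order of the initial rate in [coupling partner], near the charge of the delta run, the rate being that where two percent of its substrate are product
- order of the initial rate in [substrate], near the charge of the delta run, the rate being that where two percent of its substrate are product (one fixed amount of product, the same in the runs compared)
- the gamma run starts with 0.300 M less of substrate and of coupling partner than the delta run, and with no product. Compared where both hold the same amount of substrate, once fifteen percent of what the gamma run was charged with has turned into product, is the gamma run faster, slower or alike (within a tenth)?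
- product in the beta run at 11 min, as a share of the substrate charged

- Overall: substrate + coupling partner -> product, with free catalyst as catalyst.
- Constant volume, constant temperature.
- Readings of a species count what is bound in complexes too.
- An order is taken over about fifteen percent of the charge, up and down.

Between 0.70 min and 2.8 min the delta run gives 0.0766 min⁻¹ at a mean c(product) of 0.0585 M. Between 6.9 min and 11 min it gives 0.144 min⁻¹ at 0.301 M, so it is faster per unit of substrate late than early. The rise divided by the extra product is 0.276 L mol⁻¹ min⁻¹. This is the product gain, the rate per unit of substrate won for each molar of product in the flask, read while c(coupling partner) falls. Taken back to no product, the delta line leaves a catalyst term of 0.0604 min⁻¹.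

These give a ladder of times for the delta run. Product is first clearly above the scatter at 0.70 min. Next comes the product clock, one over gain times charged substrate, 7.23 min. Slowest is the catalyst clock, one over the catalyst term, 16.6 min. Both clocks are estimates, since the gain behind them is read while c(coupling partner) falls.

For the beta run we assume, as our own untested step, that the catalyst term follows the catalyst charge and the gain does not. The catalyst term becomes 0.01963 min⁻¹, and the clocks become 14.5 min and 50.9 min, both longer than the 11 min asked. The catalyst there is worth 0.0710 M of product, the amount at which the two terms are equal. Running the rule through 11 min gives us 26.8%. For the gamma run, at equal substrate it holds 0.0300 M of product against 0.330 M in the delta run, so the gain makes it slower, at 0.453 of the delta rate.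

The forecast, which says "I assume first order in catalyst, though no run tests this", gives 0.2 (−0.3 to 0.7) and 0.9 (0.7 to 1.05) for the orders, slower for the gamma run, and 22% (14% to 34%) for the beta run, the delta run with its clock scaled as if first order in everything but substrate, and lower than our figure.

The beta run gives 29.9%, with orders −0.17 and 0.73 and the gamma run slower.

    free catalyst + substrate → loaded catalyst + by-product (7.740 L mol⁻¹ min⁻¹)
    loaded catalyst + coupling partner → product + free catalyst (3.270 L mol⁻¹ min⁻¹)
    free catalyst + coupling partner ⇌ idle catalyst-reagent complex, settled at all times (2.330 L mol⁻¹)
    substrate + coupling partner + product → 2 product (0.2172 L² mol⁻² min⁻¹)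

The gamma run stands at 0.62 of the delta rate, against the 0.453 from the gain. In the beta run the product made by 11 min is 0.0748 M, and on that amount the gain read from the delta run gives an estimated 0.0206 min⁻¹ per unit of substrate.

The readings come from a simulation for substances that don't exist.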